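The numbers of this flask are assumed; what happens was integrated by code.

Reagent in this flask is consumed by two arrows: capture, which forms catalyst intermediate A on the way to target, and over-reaction, which destroys target.

    reagent + free catalyst + target → free catalyst + over-reaction product (k1 = 620 M⁻² min⁻¹)
    reagent + free catalyst → catalyst intermediate A (k2 = 120 M⁻¹ min⁻¹)
    substrate + catalyst intermediate A ⇌ catalyst intermediate B (K3 = 3.2 M⁻¹, k3 = 210 M⁻¹ min⁻¹)
    catalyst intermediate B → free catalyst + target (k4 = 4.9 min⁻¹)

substrate 0.20 M; reagent 0.160 M (fed, over 1.5 min); free catalyst 2.0 mM; time 10 h; the fed solution adds 1.0 times the starting volume

* how much target there is at 10 h, in percent of the substrate charged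
* how much over-reaction product there is at 10 h, in percent of the substrate charged

**Over-reaction number.** Both arrows go in proportion to reagent times free catalyst, so their ratio contains neither and follows target. The feed of 1.5 min is shorter than the 2.9 min half-life of reagent by capture alone, the other concentrations held at their charge, so this reckoning puts the flask at 2.00 starting volumes from the outset. The over-reaction rate over the capture rate, with target standing at the whole substrate charge, is then 0.517: the over-reaction number σ, a selectivity factor.

**Rate per reagent.** Reagent is the limiting reagent, and its charge equals 80.0% of the substrate charge. Target first forms one for one with reagent consumed. At target fraction p, this gain is slowed by two factors: 1 − σp, for target removed, and 1/(1 + σp), for reagent diverted.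

**Accumulated slowing.** That same half-life, with its concentrations held at their charge, is short against the 10 h allowed, so the reckoning runs to the end of the reagent. Mean target is taken as half the final amount. Starting from 80.0% as the final amount gives 52.6%, which overstates the slowing. Repeating with that amount gives 60.9%, which understates it. The middle is 56.7% target. Each over-reaction product took two reagents and each target one, so the remainder gives 11.6% over-reaction product.

**The forecast.** It gives 58.1% target and 11% over-reaction product, on the ground that the ratio of the two fluxes is “independent of the catalyst states”. Its target stands above this reckoning.

**The result.** The flask gives 58.4% target and 10.8% over-reaction product, with reagent at 0%. Its closing ratio of over-reaction rate to capture rate, by σ, is 0.302. The neighbour with 0.096 M of reagent has a charge equal to 48.0% of the substrate charge. The same passes give 37.4% and 39.5%, so 38.5% target and 4.77% over-reaction product. That neighbour gives 39.2% target and 4.42% over-reaction product, with reagent at 0% and substrate at 56.4%.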